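**Retrosynthetic overview**

- The target has no stereocenter and no ring to build. In ring B the ether oxygen (C6) and the carboxyl carbon (C1) sit on neighbouring carbons, and the C2 oxygen flanks C1 on its other side; the strategy rests on this C2-O / C1-CO2H / C6-OAr triad.
- Both the C6(B)–O bond and the C1(B)–CO2H bond are disconnected in one step: a ring B aryne (C1≡C6, acetal oxygen on C2) takes up the ring A phenoxide at C6 and carbon dioxide at C1.
- Aryne precursor 11 comes from 2-chloro-3-methylphenol: MOM ether, sterically controlled C–H borylation/oxidation (oxygen para to chlorine), carbamate-directed C1 silylation, triflation.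
- Ring A phenol 16 comes from o-vanillin: Elbs para-hydroxylation, 5-O-benzylation, dioxolane as a masked ester carbon.
- After the coupling: acetal hydrolysis, oxidative methyl esterification of the aldehyde, one BCl3 step to remove benzyl and MOM. Both benzene rings are bought; no ring is formed.

Key step: step 9

Assumption: ring B is numbered C1 (carboxyl), C2 (hydroxyl), C3 (chlorine), C4 (methyl), C5 (hydrogen), C6 (ether oxygen); the C2 oxygen is carried as a methoxymethyl ether because the C–H borylation that sets the ring B oxygen pattern would also attack the phenyl C–H bonds of a benzyl group; 2-chloro-3-methylphenol and o-vanillin are taken as commercial.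

**Route**

Step 1
Reactants: 1 2-chloro-3-methylphenol
Product: 2 2-chloro-1-(methoxymethoxy)-3-methylbenzene
Conditions: MOMCl, i-Pr2NEt, CH2Cl2, 0 °C to rt
Reagents that add atoms: chloromethyl methyl ether COCCl
Why: Williamson-type O-alkylation of the phenol gives an acetal ether that is inert to the iridium catalyst and to organolithium reagents and later directs the lithiation.

Step 2
Reactants: 2 2-chloro-1-(methoxymethoxy)-3-methylbenzene
Product: 4 4-chloro-3-(methoxymethoxy)-5-methylphenol, via aryl boronate 3 (not isolated)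
Conditions: [Ir(OMe)(cod)]2 (cat.), 4,4'-di-tert-butyl-2,2'-bipyridine (cat.), B2pin2 (0.6 equiv), THF, 80 °C; then 30% H2O2, aq NaOH, 0 °C
Reagents that add atoms: bis(pinacolato)diboron CC1(C)OB(OC1(C)C)B1OC(C)(C)C(C)(C)O1 (boryl group of 3); hydrogen peroxide OO (phenol oxygen of 4)
Why: Iridium-catalysed C–H borylation is sterically controlled, so the 1,2,3-trisubstituted ring should react only at the one C–H with no ortho neighbour (para to chlorine), and alkaline peroxide oxidation of the boronate then gives the phenol.

Step 3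
Reactants: 4 4-chloro-3-(methoxymethoxy)-5-methylphenol
Product: 5 4-chloro-3-(methoxymethoxy)-5-methylphenyl N-(propan-2-yl)carbamate
Conditions: i-PrNCO, Et3N (cat.), CH2Cl2, rt
Reagents that add atoms: isopropyl isocyanate CC(C)N=C=O
Why: Base-catalysed addition of the phenol to the isocyanate gives the secondary carbamate, a metalation director that can later be removed under mild base.

Step 4
Reactants: 5 4-chloro-3-(methoxymethoxy)-5-methylphenyl N-(propan-2-yl)carbamate
Product: 9 4-chloro-3-(methoxymethoxy)-5-methyl-2-(trimethylsilyl)phenyl N-(propan-2-yl)carbamate, via N-silyl carbamate 6 (not isolated), via aryllithium 7 (not isolated), via bis-silyl carbamate 8 (not isolated)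
Conditions: TBSOTf, TMEDA, Et2O, 0 °C to rt; n-BuLi (2 equiv), TMEDA, −78 °C; TMSCl, −78 °C to rt; cold aq NaHSO4 work-up
Reagents that add atoms: tert-butyldimethylsilyl triflate CC(C)(C)[Si](C)(C)OS(=O)(=O)C(F)(F)F (N-silyl group of 6 to 8); n-butyllithium [Li]CCCC (lithium of 7); chlorotrimethylsilane C[Si](C)(C)Cl
Why: Directed ortho-metalation: after in situ N-silylation of the carbamate, lithiation should occur at the ring carbon flanked by both the carbamate oxygen and the MOM oxygen (cooperating directors), the aryllithium is silylated, and the N-silyl group is lost on aqueous work-up.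

Step 5
Reactants: 9 4-chloro-3-(methoxymethoxy)-5-methyl-2-(trimethylsilyl)phenyl N-(propan-2-yl)carbamate
Product: 11 4-chloro-3-(methoxymethoxy)-5-methyl-2-(trimethylsilyl)phenyl trifluoromethanesulfonate, via silyl phenol 10 (not isolated)
Conditions: DBU, Et2NH, MeCN, 40 °C; then PhNTf2, rt
Reagents that add atoms: N-phenylbis(trifluoromethanesulfonimide) O=S(=O)(N(c1ccccc1)S(=O)(=O)C(F)(F)F)C(F)(F)F
Why: E1cB cleavage of the secondary carbamate (the isocyanate is trapped by Et2NH as a urea) frees the ortho-silyl phenoxide, which is O-sulfonylated in the same pot by the triflimide.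

Step 6
Reactants: 12 o-vanillin (2-hydroxy-3-methoxybenzaldehyde)
Product: 14 2,5-dihydroxy-3-methoxybenzaldehyde, via aryl sulfate 13 (not isolated)
Conditions: K2S2O8, aq NaOH, 0 °C to rt, N2; then aq HCl, 70 °C
Reagents that add atoms: potassium peroxodisulfate K2S2O8 [K+].[K+].[O-]S(=O)(=O)OOS(=O)(=O)[O-]
Why: Elbs persulfate oxidation: the phenoxide attacks the peroxide oxygen through its free para carbon to give the aryl sulfate, and acid hydrolysis of the sulfate frees the hydroquinone.

Step 7
Reactants: 14 2,5-dihydroxy-3-methoxybenzaldehyde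
Product: 15 5-(benzyloxy)-2-hydroxy-3-methoxybenzaldehyde
Conditions: BnBr (1.05 equiv), K2CO3 (1.0 equiv), acetone, reflux, N2
Reagents that add atoms: benzyl bromide BrCc1ccccc1
Why: Williamson etherification with one equivalent of base should go to the C5 hydroxyl, because the C2 hydroxyl is hydrogen-bonded to the formyl group and flanked by two substituents.

Step 8
Reactants: 15 5-(benzyloxy)-2-hydroxy-3-methoxybenzaldehyde
Product: 16 4-(benzyloxy)-2-(1,3-dioxolan-2-yl)-6-methoxyphenol
Conditions: ethylene glycol, p-TsOH (cat.), toluene, reflux, Dean–Stark trap; Et3N quench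
Reagents that add atoms: ethylene glycol OCCO
Why: Acid-catalysed acetalisation driven by azeotropic removal of water masks the formyl carbon, the later ester carbon, as a group that an aryl anion cannot attack.

Step 9
Reactants: 11 4-chloro-3-(methoxymethoxy)-5-methyl-2-(trimethylsilyl)phenyl trifluoromethanesulfonate; 16 4-(benzyloxy)-2-(1,3-dioxolan-2-yl)-6-methoxyphenol; 17 carbon dioxide
Product: 21 6-[4-(benzyloxy)-2-(1,3-dioxolan-2-yl)-6-methoxyphenoxy]-3-chloro-2-(methoxymethoxy)-4-methylbenzoic acid, via potassium phenoxide 18 (not isolated), via aryne 19 (not isolated), via aryl anion 20 (not isolated)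
Conditions: 16 (1.3 equiv), KH, THF, 0 °C; then 18-crown-6, KF, CO2 (1 atm), slow addition of 11, 0 °C to rt; cold dilute HCl to pH 3
Reagents that add atoms: potassium hydride KH [K+].[H-] (counter-ion of 18 and 20 only)
Why: Proposed new method: fluoride attacks the silicon of 11 and triflate leaves to give aryne 19, whose C1≡C6 bond is distorted by the inductively withdrawing C2 oxygen so that C6 is the electrophilic end; phenoxide 18, which can react only through oxygen because its ortho and para carbons are all substituted, adds at C6, and the aryl anion 20 left at C1 next to the C2 oxygen is carboxylated by CO2. The closest known reaction type is the fluoride-triggered three-component coupling of silylaryl triflate derived arynes with amines and CO2 to give anthranilic acids, together with the known O-arylation of phenols by such arynes; the new element is an anionic, doubly ortho-substituted phenoxide as the first component. No ring is closed and no stereocenter is formed. The step needs addition at C6 and not at C1, which the C2 oxygen secures electronically and the unhindered C5–H side supports sterically. It also needs capture of the anion by CO2 rather than by a proton or an acyl group, which is secured by making the phenoxide with KH (no conjugate acid remains) and by carrying the ring A carboxyl carbon as a dioxolane, so that no xanthone can close.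

Step 10
Reactants: 21 6-[4-(benzyloxy)-2-(1,3-dioxolan-2-yl)-6-methoxyphenoxy]-3-chloro-2-(methoxymethoxy)-4-methylbenzoic acid
Product: 22 6-[4-(benzyloxy)-2-formyl-6-methoxyphenoxy]-3-chloro-2-(methoxymethoxy)-4-methylbenzoic acid
Conditions: 1 M aq HCl, THF, 0 °C to rt
Reagents that add atoms: water O
Why: Acid-catalysed acetal hydrolysis through the benzylic oxocarbenium ion frees the aldehyde, while the aryl MOM ether, which needs stronger acid or an alcohol solvent, should survive.

Step 11
Reactants: 22 6-[4-(benzyloxy)-2-formyl-6-methoxyphenoxy]-3-chloro-2-(methoxymethoxy)-4-methylbenzoic acid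
Product: 24 6-[4-(benzyloxy)-2-methoxy-6-(methoxycarbonyl)phenoxy]-3-chloro-2-(methoxymethoxy)-4-methylbenzoic acid, via methyl hemiacetal 23 (not isolated)
Conditions: I2, KOH, MeOH, 0 °C; aq Na2S2O3, then acidification
Reagents that add atoms: methanol CO
Why: Iodine-mediated oxidative esterification: the aldehyde forms hemiacetal 23 in methanol and hypoiodite oxidises it to the methyl ester, while the ring B carboxylate is inert, so the two carboxyl groups end differentiated without a protecting group.

Step 12
Reactants: 24 6-[4-(benzyloxy)-2-methoxy-6-(methoxycarbonyl)phenoxy]-3-chloro-2-(methoxymethoxy)-4-methylbenzoic acid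
Product: 25 isodihydromaldoxin
Conditions: BCl3 (excess), pentamethylbenzene, CH2Cl2, −78 to 0 °C; aq work-up
Reagents that add atoms: none
Why: Lewis acid ether cleavage: BCl3 should remove the aryl benzyl ether and the MOM acetal at low temperature with pentamethylbenzene capturing the benzyl cation (Friedel–Crafts), while the aryl chloride, the methyl ester and the aryl methyl ether, which has no carbonyl group ortho to it for chelation, should be left intact.

**Compound list**

1 | 2-chloro-3-methylphenol | Cc1cccc(O)c1Cl | starting material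
2 | 2-chloro-1-(methoxymethoxy)-3-methylbenzene | COCOc1cccc(C)c1Cl | intermediate
3 | 2-[4-chloro-3-(methoxymethoxy)-5-methylphenyl]-4,4,5,5-tetramethyl-1,3,2-dioxaborolane | COCOc1cc(B2OC(C)(C)C(C)(C)O2)cc(C)c1Cl | intermediate
4 | 4-chloro-3-(methoxymethoxy)-5-methylphenol | COCOc1cc(O)cc(C)c1Cl | intermediate
5 | 4-chloro-3-(methoxymethoxy)-5-methylphenyl N-(propan-2-yl)carbamate | COCOc1cc(OC(=O)NC(C)C)cc(C)c1Cl | intermediate
6 | 4-chloro-3-(methoxymethoxy)-5-methylphenyl N-(tert-butyldimethylsilyl)-N-(propan-2-yl)carbamate | COCOc1cc(OC(=O)N(C(C)C)[Si](C)(C)C(C)(C)C)cc(C)c1Cl | intermediate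
7 | [6-{[(tert-butyldimethylsilyl)(propan-2-yl)carbamoyl]oxy}-3-chloro-2-(methoxymethoxy)-4-methylphenyl]lithium | COCOc1c(Cl)c(C)cc(OC(=O)N(C(C)C)[Si](C)(C)C(C)(C)C)c1[Li] | intermediate
8 | 4-chloro-3-(methoxymethoxy)-5-methyl-2-(trimethylsilyl)phenyl N-(tert-butyldimethylsilyl)-N-(propan-2-yl)carbamate | COCOc1c(Cl)c(C)cc(OC(=O)N(C(C)C)[Si](C)(C)C(C)(C)C)c1[Si](C)(C)C | intermediate
9 | 4-chloro-3-(methoxymethoxy)-5-methyl-2-(trimethylsilyl)phenyl N-(propan-2-yl)carbamate | COCOc1c(Cl)c(C)cc(OC(=O)NC(C)C)c1[Si](C)(C)C | intermediate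
10 | 4-chloro-3-(methoxymethoxy)-5-methyl-2-(trimethylsilyl)phenol (present as its DBU salt) | COCOc1c(Cl)c(C)cc(O)c1[Si](C)(C)C | intermediate
11 | 4-chloro-3-(methoxymethoxy)-5-methyl-2-(trimethylsilyl)phenyl trifluoromethanesulfonate | COCOc1c(Cl)c(C)cc(OS(=O)(=O)C(F)(F)F)c1[Si](C)(C)C | intermediate
12 | o-vanillin (2-hydroxy-3-methoxybenzaldehyde) | COc1cccc(C=O)c1O | starting material
13 | potassium 3-formyl-4-hydroxy-5-methoxyphenyl sulfate | COc1cc(OS(=O)(=O)[O-])cc(C=O)c1O.[K+] | intermediate
14 | 2,5-dihydroxy-3-methoxybenzaldehyde | COc1cc(O)cc(C=O)c1O | intermediate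
15 | 5-(benzyloxy)-2-hydroxy-3-methoxybenzaldehyde | COc1cc(OCc2ccccc2)cc(C=O)c1O | intermediate
16 | 4-(benzyloxy)-2-(1,3-dioxolan-2-yl)-6-methoxyphenol | COc1cc(OCc2ccccc2)cc(C2OCCO2)c1O | intermediate
17 | carbon dioxide | O=C=O | starting material
18 | potassium 4-(benzyloxy)-2-(1,3-dioxolan-2-yl)-6-methoxyphenolate | COc1cc(OCc2ccccc2)cc(C2OCCO2)c1[O-].[K+] | intermediate
19 | 4-chloro-3-(methoxymethoxy)-5-methyl-1,2-didehydrobenzene (ring B aryne, triple bond C1≡C6) | COCOC1=C(Cl)C(C)=CC#C1 | intermediate
20 | {6-[4-(benzyloxy)-2-(1,3-dioxolan-2-yl)-6-methoxyphenoxy]-3-chloro-2-(methoxymethoxy)-4-methylphenyl}potassium | COCOc1[c-]c(Oc2c(OC)cc(OCc3ccccc3)cc2C2OCCO2)cc(C)c1Cl.[K+] | intermediate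
21 | 6-[4-(benzyloxy)-2-(1,3-dioxolan-2-yl)-6-methoxyphenoxy]-3-chloro-2-(methoxymethoxy)-4-methylbenzoic acid | COCOc1c(Cl)c(C)cc(Oc2c(OC)cc(OCc3ccccc3)cc2C2OCCO2)c1C(=O)O | intermediate
22 | 6-[4-(benzyloxy)-2-formyl-6-methoxyphenoxy]-3-chloro-2-(methoxymethoxy)-4-methylbenzoic acid | COCOc1c(Cl)c(C)cc(Oc2c(OC)cc(OCc3ccccc3)cc2C=O)c1C(=O)O | intermediate
23 | 6-{4-(benzyloxy)-2-[hydroxy(methoxy)methyl]-6-methoxyphenoxy}-3-chloro-2-(methoxymethoxy)-4-methylbenzoic acid (racemic hemiacetal, present as potassium salt) | COCOc1c(Cl)c(C)cc(Oc2c(OC)cc(OCc3ccccc3)cc2C(O)OC)c1C(=O)O | intermediate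
24 | 6-[4-(benzyloxy)-2-methoxy-6-(methoxycarbonyl)phenoxy]-3-chloro-2-(methoxymethoxy)-4-methylbenzoic acid | COCOc1c(Cl)c(C)cc(Oc2c(OC)cc(OCc3ccccc3)cc2C(=O)OC)c1C(=O)O | intermediate
25 | isodihydromaldoxin, 3-chloro-2-hydroxy-6-[4-hydroxy-2-methoxy-6-(methoxycarbonyl)phenoxy]-4-methylbenzoic acid | COC(=O)c1cc(O)cc(OC)c1Oc1cc(C)c(Cl)c(O)c1C(=O)O | target

**Step count and risks**

Total step count: 12. Longest linear sequence: 9 steps (steps 1 to 5, then 9 to 12); the ring A arm (steps 6 to 8) joins at step 9.

Steps most likely to fail: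

1. Step 9. The aryl anion may be protonated before it meets CO2. Alternatively, under CO2 the phenoxide may rest as its carbonate half-ester and add through the carbonate oxygen, after which the anion would take the acyl group and give an aryl ester instead of the ether acid. The fallback forms the two bonds one after the other by known reactions. It sets out from 11 and 16: CsF in MeCN at rt (aryne O-arylation of a phenol, same regiochemistry) should give the diaryl ether 2-{5-(benzyloxy)-2-[4-chloro-3-(methoxymethoxy)-5-methylphenoxy]-3-methoxyphenyl}-1,3-dioxolane F1. Directed ortho-lithiation with n-BuLi and TMEDA in THF at −40 °C should then remove the ring B C1 hydrogen, which lies between the chelating MOM oxygen and the aryloxy oxygen and is further acidified by the ring chlorine, to give {6-[4-(benzyloxy)-2-(1,3-dioxolan-2-yl)-6-methoxyphenoxy]-3-chloro-2-(methoxymethoxy)-4-methylphenyl}lithium F2. A CO2 quench and cold acidification bring the sequence back to the route at 21.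

2. Step 4. The silyl triflate may attack the MOM acetal during N-silylation, or lithiation may be slow at the crowded carbon between the two oxygens and drift to other sites. The fallback avoids the silyl triflate by using a tertiary carbamate. It sets out from 4: Et2NCOCl and K2CO3 in MeCN should give 4-chloro-3-(methoxymethoxy)-5-methylphenyl N,N-diethylcarbamate F3. s-BuLi and TMEDA in THF at −78 °C should give [3-chloro-6-[(diethylcarbamoyl)oxy]-2-(methoxymethoxy)-4-methylphenyl]lithium F4, which TMSCl converts to 4-chloro-3-(methoxymethoxy)-5-methyl-2-(trimethylsilyl)phenyl N,N-diethylcarbamate F5. Reductive cleavage of the carbamate with LiAlH4 in THF then gives the free phenol, so the sequence comes back to the route at 10, which is triflated with PhNTf2 and DBU as in the second half of step 5 to give 11.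

3. Step 11. Hypoiodite may iodinate the electron-rich ring A, or oxidation of the hindered hemiacetal may stall while the aldehyde disproportionates in base. The fallback separates oxidation from esterification. It sets out from 22: Pinnick oxidation (NaClO2, NaH2PO4, 2-methyl-2-butene, t-BuOH–H2O) should give the diacid 6-[4-(benzyloxy)-2-carboxy-6-methoxyphenoxy]-3-chloro-2-(methoxymethoxy)-4-methylbenzoic acid F6. Fischer esterification with HCl in MeOH at 50 °C should esterify only the ring A acid, because the ring B acid is substituted at both ortho positions, and should remove the MOM group at the same time, giving 6-[4-(benzyloxy)-2-methoxy-6-(methoxycarbonyl)phenoxy]-3-chloro-2-hydroxy-4-methylbenzoic acid F7. BCl3 with pentamethylbenzene, as in step 12, then removes the benzyl group and the sequence comes back to the route at 25.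

**Further compounds**

F1 | step 9 | 2-{5-(benzyloxy)-2-[4-chloro-3-(methoxymethoxy)-5-methylphenoxy]-3-methoxyphenyl}-1,3-dioxolane | COCOc1cc(Oc2c(OC)cc(OCc3ccccc3)cc2C2OCCO2)cc(C)c1Cl
F2 | step 9 | {6-[4-(benzyloxy)-2-(1,3-dioxolan-2-yl)-6-methoxyphenoxy]-3-chloro-2-(methoxymethoxy)-4-methylphenyl}lithium | COCOc1c([Li])c(Oc2c(OC)cc(OCc3ccccc3)cc2C2OCCO2)cc(C)c1Cl
F3 | step 4 | 4-chloro-3-(methoxymethoxy)-5-methylphenyl N,N-diethylcarbamate | COCOc1cc(OC(=O)N(CC)CC)cc(C)c1Cl
F4 | step 4 | [3-chloro-6-[(diethylcarbamoyl)oxy]-2-(methoxymethoxy)-4-methylphenyl]lithium | COCOc1c(Cl)c(C)cc(OC(=O)N(CC)CC)c1[Li]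
F5 | step 4 | 4-chloro-3-(methoxymethoxy)-5-methyl-2-(trimethylsilyl)phenyl N,N-diethylcarbamate | COCOc1c(Cl)c(C)cc(OC(=O)N(CC)CC)c1[Si](C)(C)C
F6 | step 11 | 6-[4-(benzyloxy)-2-carboxy-6-methoxyphenoxy]-3-chloro-2-(methoxymethoxy)-4-methylbenzoic acid | COCOc1c(Cl)c(C)cc(Oc2c(OC)cc(OCc3ccccc3)cc2C(=O)O)c1C(=O)O
F7 | step 11 | 6-[4-(benzyloxy)-2-methoxy-6-(methoxycarbonyl)phenoxy]-3-chloro-2-hydroxy-4-methylbenzoic acid | COC(=O)c1cc(OCc2ccccc2)cc(OC)c1Oc1cc(C)c(Cl)c(O)c1C(=O)O
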